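The benzene ring is made last by disconnecting its C1–C2 bond. The substitution pattern, O-geranyl on C4 para to the C1 acyl group and flanked by the C3 methyl and C5 acetyl, maps onto a 5-acyl-4-alkoxy-3-methyl-2-pyranone: the lactone carbonyl becomes C2–OH, and pyranone C6 with its methyl becomes the C5 acetyl. In one operation methoxide opens the lactone, the chain methylene closes the carbocycle by Claisen condensation onto the freed ester, and enolization gives the arene. The precursor is a 4-geranyloxy-3,6-dimethyl-2-pyranone carrying the (R)-4-methyl-3-oxohexanoyl chain on C5; its ether is installed while O4 is the only hydroxyl, so no phenols need to be told apart.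

Key step: step 9

Remark: "geranyl" means (2E)-3,7-dimethylocta-2,6-dien-1-yl; polycarbonyl compounds are drawn as one keto tautomer although they will exist largely as enols or metal chelates; the single stereocentre of the target is R.

**Step 1**
Reactants: 1 methylmalonic acid
Product: 2 methylmalonyl dichloride
Conditions: SOCl2 (excess), 50 °C; excess reagent removed under reduced pressure; used crude
Reagents that add atoms: thionyl chloride, O=S(Cl)Cl
Why: Standard conversion of a carboxylic acid into its chloride through the acyl chlorosulfite (nucleophilic acyl substitution), run below 60 °C so that the malonic diacid neither decarboxylates nor loses HCl to a ketene, the moisture-sensitive dichloride being used without purification.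

**Step 2**
Reactants: 2 methylmalonyl dichloride; 3 acetylacetone (pentane-2,4-dione)
Product: 5 5-acetyl-4-hydroxy-3,6-dimethyl-2H-pyran-2-one, via C-acylated acid chloride 4 (not isolated)
Conditions: 1,2-dichloroethane, 0 °C → 60 °C, N2 purge to remove HCl, no base
Reagents that add atoms: none
Why: Double acylation of a 1,3-diketone by a malonyl dichloride, a known route to 5-acyl-4-hydroxy-2-pyranones: the central carbon of 3 is C-acylated to give 4, an enol oxygen then closes the lactone on the second acid chloride (6-exo-trig O-acylation) and the new 1,3-dicarbonyl unit enolizes to the 4-hydroxy form; the two acetyl groups of 3 are equivalent, so only one pyranone can form, and the C3 methyl blocks a second annulation.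

**Step 3**
Reactants: 5 5-acetyl-4-hydroxy-3,6-dimethyl-2H-pyran-2-one; 6 geraniol
Product: 7 5-acetyl-4-(geranyloxy)-3,6-dimethyl-2H-pyran-2-one
Conditions: PPh3, DIAD, THF, 0 °C → rt; purification and storage below 30 °C
Reagents that add atoms: none
Why: Mitsunobu etherification: the vinylogous-acid hydroxyl on C4 is the only OH in 5 and acidic enough to protonate the betaine, and its oxygen displaces Ph3PO from the primary allylic carbon of activated geraniol by SN2, which leaves the E alkene untouched; heating is avoided because a 4-allyloxy-2-pyranone can undergo a [3,3] shift to C3.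

**Step 4**
Reactants: 8 (R)-4-benzyl-2-oxazolidinone; 9 butanoyl chloride
Product: 11 (R)-4-benzyl-3-butanoyl-2-oxazolidinone, via lithiated oxazolidinone 10 (not isolated)
Conditions: n-BuLi, THF, −78 °C; then 9, −78 → 0 °C; aq. NH4Cl
Reagents that add atoms: none
Why: Standard N-acylation of a lithiated oxazolidinone by an acid chloride (imide formation ahead of an Evans alkylation), which does not touch the C4 stereocentre of the auxiliary.

**Step 5**
Reactants: 11 (R)-4-benzyl-3-butanoyl-2-oxazolidinone
Product: 13 (R)-4-benzyl-3-[(R)-2-methylbutanoyl]-2-oxazolidinone, via sodium Z-enolate 12 (not isolated)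
Conditions: NaN(SiMe3)2, THF, −78 °C; then MeI (excess), −78 → −40 °C; chromatography or recrystallization to one diastereomer
Reagents that add atoms: iodomethane, CI
Why: Evans asymmetric alkylation: the chelated sodium Z-enolate 12 is methylated on the face opposite the C4 benzyl group, which for the (R)-auxiliary and a butanoyl chain sets the (R) configuration at the new α-carbon; methylation is the least selective of these alkylations, so the minor diastereomer is removed at this stage.

**Step 6**
Reactants: 13 (R)-4-benzyl-3-[(R)-2-methylbutanoyl]-2-oxazolidinone
Product: 15 (R)-2-methylbutanoic acid, via peroxy acid 14 (not isolated)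
Conditions: LiOH, H2O2 (30% aq.), THF/H2O, 0 °C; then aq. Na2SO3; extract 8 (CH2Cl2); acidify with HCl, extract (Et2O), concentrate with care
Reagents that add atoms: hydrogen peroxide, OO
Why: Hydroperoxide cleavage of an N-acyloxazolidinone (removal of the Evans auxiliary): LiOOH attacks the exocyclic imide carbonyl, sulfite reduces peroxy acid 14 to the acid, and the mild non-enolizing conditions keep the α-stereocentre and return auxiliary 8, the expected levorotation of the acid serving as a check of the (R) configuration.

**Step 7**
Reactants: 15 (R)-2-methylbutanoic acid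
Product: 17 1-[(R)-2-methylbutanoyl]-1H-benzotriazole, via (R)-2-methylbutanoyl chloride 16 (not isolated)
Conditions: (COCl)2, cat. DMF, CH2Cl2, 0 °C → rt; then 1H-benzotriazole (3 equiv), 0 °C → rt; filter, wash
Reagents that add atoms: 1H-benzotriazole, c1ccc2[nH]nnc2c1
Why: Acid chloride formation under Vilsmeier catalysis followed by N-acylation of benzotriazole, with excess benzotriazole as the only HCl acceptor, so that no tertiary amine is present to turn 16 into a ketene and the α-stereocentre is kept; the N-acylbenzotriazole is a neutral, storable acyl donor.

**Step 8**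
Reactants: 7 5-acetyl-4-(geranyloxy)-3,6-dimethyl-2H-pyran-2-one; 17 1-[(R)-2-methylbutanoyl]-1H-benzotriazole
Product: 19 4-(geranyloxy)-3,6-dimethyl-5-[(4R)-4-methyl-3-oxohexanoyl]-2H-pyran-2-one, via bromomagnesium enolate 18 (not isolated)
Conditions: MgBr2·OEt2 (3 equiv), i-Pr2NEt (3.5 equiv), CH2Cl2, 0 °C → rt; cold dilute HCl work-up; used promptly
Reagents that add atoms: none
Why: Crossed Claisen C-acylation of a methyl ketone by soft enolization (MgBr2·OEt2 and a tertiary amine with an N-acylbenzotriazole donor), a known 1,3-diketone synthesis: the Mg-bound acetyl group of 7 is deprotonated at its methyl to give 18, which is acylated at carbon, and the product stays on magnesium as its diketonate, which stops a second acylation and keeps enolization at the central carbon, away from the stereocentre.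

**Step 9**
Reactants: 19 4-(geranyloxy)-3,6-dimethyl-5-[(4R)-4-methyl-3-oxohexanoyl]-2H-pyran-2-one
Product: 22 (2R)-1-[3-acetyl-4-(geranyloxy)-2,6-dihydroxy-5-methylphenyl]-2-methylbutan-1-one (target), via ring-opened methyl ester 20 (not isolated), via cyclohexenedione tautomer 21 (not isolated)
Conditions: Mg(OMe)2 (4 equiv), MeOH, rt → 45 °C, Ar; then cold dilute HCl to pH 3–4
Reagents that add atoms: none
Why: Proposed new method: methoxide bound to magnesium adds to the lactone carbonyl C2 of 19 and expels O1 as a 1,3-dicarbonyl enolate to give ester 20, whose former ring bond C3=C4 holds the ester cis to C5 and thus next to the 3-oxoacyl chain; the chain methylene carbon then attacks the ester carbonyl with loss of methoxide, and trione 21 enolizes to the arene. The closest known reaction type is the Mg(OMe)2-induced Claisen-mode conversion of 4-methoxy-6-(2-oxoalkyl)-2-pyranones into 4-O-methyl acylphloroglucinols; untested here is a dicarbonyl chain on C5 of a fully substituted pyranone, which after opening offers the same pair of partners, a β-alkoxy enoate and a β-diketone methylene. The benzene ring is the only ring formed and closes by a 6-exo-trig Claisen (Dieckmann-type) acylation that makes the C1–C2 bond, while pyranone C6 and its methyl remain as the C5 acetyl group. No stereocentre is created, and the (R) centre is spared because the carbonyl next to it belongs to a diketonate, and later to a chelated aryl ketone, that enolizes towards the central carbon or the ring and not towards the stereocentre. The selectivity needed is C-acylation by the chain methylene at the ester, in preference to attack by the acetyl methyl, aldol addition to a ketone or displacement of the geranyloxy group at C4 by methoxide: the methylene is far more acidic than the methyl, magnesium chelation steers such polycarbonyl anions to ester acylation, and C4 is screened by the C3 methyl and the C5 acyl group. O-cyclization of 20 at either enol oxygen is harmless, since the pyranones so formed reopen under the same conditions and only aromatization takes material out of the equilibrium.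

**Compound list**
1 | methylmalonic acid | CC(C(=O)O)C(=O)O | starting material
2 | methylmalonyl dichloride | CC(C(=O)Cl)C(=O)Cl | intermediate
3 | acetylacetone (pentane-2,4-dione) | CC(=O)CC(C)=O | starting material
4 | 4-acetyl-2-methyl-3,5-dioxohexanoyl chloride (C-acylated acid chloride, not isolated) | CC(C(=O)Cl)C(=O)C(C(C)=O)C(C)=O | intermediate
5 | 5-acetyl-4-hydroxy-3,6-dimethyl-2H-pyran-2-one | CC(=O)C1=C(C)OC(=O)C(C)=C1O | intermediate
6 | geraniol, (2E)-3,7-dimethylocta-2,6-dien-1-ol | OC/C=C(\C)CCC=C(C)C | starting material
7 | 5-acetyl-4-(geranyloxy)-3,6-dimethyl-2H-pyran-2-one | CC(=O)C1=C(C)OC(=O)C(C)=C1OC/C=C(\C)CCC=C(C)C | intermediate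
8 | (R)-4-benzyl-2-oxazolidinone | O=C1N[C@H](Cc2ccccc2)CO1 | starting material
9 | butanoyl chloride | CCCC(=O)Cl | starting material
10 | lithium salt of 8, lithium (4R)-4-benzyl-2-oxo-1,3-oxazolidin-3-ide (not isolated) | [Li+].O=C1[N-][C@H](Cc2ccccc2)CO1 | intermediate
11 | (R)-4-benzyl-3-butanoyl-2-oxazolidinone | CCCC(=O)N1[C@H](Cc2ccccc2)COC1=O | intermediate
12 | sodium (Z)-enolate of 11 (not isolated) | [Na+].CC/C=C(\[O-])N1[C@H](Cc2ccccc2)COC1=O | intermediate
13 | (R)-4-benzyl-3-[(R)-2-methylbutanoyl]-2-oxazolidinone | CC[C@@H](C)C(=O)N1[C@H](Cc2ccccc2)COC1=O | intermediate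
14 | (R)-2-methylperoxybutanoic acid, formed as its lithium salt (not isolated) | CC[C@@H](C)C(=O)OO | intermediate
15 | (R)-2-methylbutanoic acid | CC[C@@H](C)C(=O)O | intermediate
16 | (R)-2-methylbutanoyl chloride (not isolated) | CC[C@@H](C)C(=O)Cl | intermediate
17 | 1-[(R)-2-methylbutanoyl]-1H-benzotriazole | CC[C@@H](C)C(=O)n1nnc2ccccc21 | intermediate
18 | bromomagnesium enolate of 7 at the acetyl group (not isolated) | C=C(O[Mg]Br)C1=C(C)OC(=O)C(C)=C1OC/C=C(\C)CCC=C(C)C | intermediate
19 | 4-(geranyloxy)-3,6-dimethyl-5-[(4R)-4-methyl-3-oxohexanoyl]-2H-pyran-2-one | CC[C@@H](C)C(=O)CC(=O)C1=C(C)OC(=O)C(C)=C1OC/C=C(\C)CCC=C(C)C | intermediate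
20 | methyl (2E,8R)-4-acetyl-3-(geranyloxy)-2,8-dimethyl-5,7-dioxodec-2-enoate, ester and C4 cis on the double bond (not isolated) | COC(=O)/C(C)=C(OC/C=C(\C)CCC=C(C)C)\C(C(C)=O)C(=O)CC(=O)[C@H](C)CC | intermediate
21 | 4-acetyl-5-(geranyloxy)-6-methyl-2-[(2R)-2-methylbutanoyl]cyclohex-5-ene-1,3-dione (not isolated) | CC[C@@H](C)C(=O)C1C(=O)C(C)=C(OC/C=C(\C)CCC=C(C)C)C(C(C)=O)C1=O | intermediate
22 | (2R)-1-[3-acetyl-4-(geranyloxy)-2,6-dihydroxy-5-methylphenyl]-2-methylbutan-1-one | CC[C@@H](C)C(=O)c1c(O)c(C)c(OC/C=C(\C)CCC=C(C)C)c(C(C)=O)c1O | target

**Step count**
Total: 9 steps. Longest linear sequence: 6 steps (8 → 11 → 13 → 15 → 17 → 19 → 22). The pyranone branch (1 → 2 → 5 → 7) has 3 steps and joins in step 8.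

**Steps most likely to fail**

1. Step 9 (ring-opening Claisen benzannulation). The tricarbonyl intermediate may fragment by retro-Claisen attack of methoxide, methoxide may displace the geranyloxy group at C4 before the ring closes, the closure may take the aldol course, or the α-stereocentre may erode on long exposure to base. The fallback uses known chemistry and a different disconnection, at the price of the built-in regiocontrol. It sets out from acid chloride 16 (made from 15 as in step 7) and geraniol 6. Friedel–Crafts acylation of commercial 2-methylphloroglucinol (2,4,6-trihydroxytoluene) with 16 (AlCl3, CH2Cl2/PhNO2, 0 °C → rt) would give (2R)-2-methyl-1-(2,4,6-trihydroxy-3-methylphenyl)butan-1-one F1. C-acetylation of the last free ring position (Ac2O, BF3·OEt2, rt → 50 °C) would give (2R)-1-(3-acetyl-2,4,6-trihydroxy-5-methylphenyl)-2-methylbutan-1-one F2. Mitsunobu etherification of F2 with 6 (PPh3, DIAD, THF, 0 °C) would come back to the route at 22. The hydroxyl between the methyl and the acetyl group is the least hindered of the three, so a preference for the wanted ether is expected, but isomeric ethers would have to be removed by chromatography and the optical purity checked after the Lewis acid steps.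

2. Step 8 (soft-enolization acylation). The allylic geranyl group may be lost from the vinylogous ester under bromide and Lewis acid, enolization may occur at the ring 6-methyl instead of the acetyl methyl (C-acylation there would still converge on ester 20 in step 9), O-acylation may compete, or the acyl donor may enolize with loss of optical purity. The fallback replaces acylation by aldol addition and oxidation. It sets out from imide 13: AlMe3 and MeNH(OMe)·HCl (CH2Cl2, 0 °C) would give (2R)-N-methoxy-N,2-dimethylbutanamide F3, and i-Bu2AlH (THF, −78 °C) would give (2R)-2-methylbutanal F4, used at once as a cold solution. The kinetic lithium enolate of 7 (LiN(SiMe3)2, THF, −78 °C) would add to F4 to give 4-(geranyloxy)-5-[(4R)-3-hydroxy-4-methylhexanoyl]-3,6-dimethyl-2H-pyran-2-one F5 as a mixture of carbinol epimers. Dess–Martin periodinane (CH2Cl2, NaHCO3, rt) would oxidize both epimers and come back to the route at 19.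

3. Step 3 (Mitsunobu O-geranylation). Alkylation may occur at the lactone carbonyl oxygen or at C3 instead of O4, the geranyl unit may be attacked in the SN2′ sense, or the hindered, hydrogen-bonded hydroxyl may not react. The fallback reverses the polarity and makes the pyranone the electrophile. It sets out from 5: (COCl)2 with cat. DMF (CH2Cl2, 0 °C → rt) would give the vinylogous acid chloride 5-acetyl-4-chloro-3,6-dimethyl-2H-pyran-2-one F6. Sodium geranyloxide (from 6 and NaH, THF, −40 → 0 °C) would replace chloride at C4 by addition–elimination and come back to the route at 7, with the oxygen regiochemistry fixed by the position of the leaving group.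

Further compounds
F1 | step 9 | (2R)-2-methyl-1-(2,4,6-trihydroxy-3-methylphenyl)butan-1-one | CC[C@@H](C)C(=O)c1c(O)cc(O)c(C)c1O
F2 | step 9 | (2R)-1-(3-acetyl-2,4,6-trihydroxy-5-methylphenyl)-2-methylbutan-1-one | CC[C@@H](C)C(=O)c1c(O)c(C)c(O)c(C(C)=O)c1O
F3 | step 8 | (2R)-N-methoxy-N,2-dimethylbutanamide | CC[C@@H](C)C(=O)N(C)OC
F4 | step 8 | (2R)-2-methylbutanal | CC[C@@H](C)C=O
F5 | step 8 | 4-(geranyloxy)-5-[(4R)-3-hydroxy-4-methylhexanoyl]-3,6-dimethyl-2H-pyran-2-one | CC[C@@H](C)C(O)CC(=O)C1=C(C)OC(=O)C(C)=C1OC/C=C(\C)CCC=C(C)C
F6 | step 3 | 5-acetyl-4-chloro-3,6-dimethyl-2H-pyran-2-one | CC(=O)C1=C(C)OC(=O)C(C)=C1Cl
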